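**Retrosynthetic overview**

- The route rests on the eastern benzene ring: its two oxygens (free C3–OH and C5–O–SO3H) sit meta to each other, symmetric about the alkyl-bearing C1. They are equivalent on the arene but distinct on a 5-alkylcyclohexane-1,3-dione once one carbonyl oxygen is a benzyl enol ether.
- Target ⇐ hydrogenolysis of three benzyl ethers ⇐ sulfation of the single free eastern phenol ⇐ dehydrogenative aromatisation of a 3-benzyloxy-5-alkylcyclohex-2-enone that already carries the hindered ester.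
- Ester C(=O)–O bond ⇐ western 2,4-bis(benzyloxy)-6-alkylbenzoyl chloride + eastern secondary carbinol (retention).
- Both six-membered carbocycles ⇐ Michael–Dieckmann annulation of one enone, (3E,12S)-12-hydroxypentadec-3-en-2-one, with a malonate. East: dimethyl malonate, spare ester removed by decarboxylation to the dione. West: diethyl malonate, ester kept, ring aromatised with Br2.
- Enone ⇐ cross-metathesis of but-3-en-2-one with (4S)-tridec-12-en-4-ol ⇐ (S)-2-propyloxirane + oct-7-enyl Grignard. Ring order: eastern carbocycle (step 3), western carbocycle (step 5, aromatic after step 6), eastern ring aromatised last (step 11).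

Key step: step 3

**Assumptions**

- The target is drawn as the free aryl hydrogen sulfate. The sulfate is carried as its sodium salt and protonated only in the last operation; the free acid should be kept cold.
- The sp3 ring carbons in 9, 10, 12, 15, 22 and 23, the branch carbon of the open-chain adducts 8 and 14, and the ring carbons of F1 to F4 are formed without control, so epimer mixtures are expected. All of these centres are lost on decarboxylation or aromatisation, so the SMILES carry no configuration there. Compounds 9, 11 and 15 are drawn as diketones although largely enolised.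

**Route**

Step 1
Reactants: 1 (S)-2-propyloxirane; 2 8-bromooct-1-ene
Product: 4 (4S)-tridec-12-en-4-ol, via oct-7-enylmagnesium bromide 3 (not isolated)
Conditions: 2, Mg, THF, rt → 40 °C; then CuI (10 mol%), 1, THF, −30 → 0 °C; 1 M HCl, 0 °C
Reagents that add atoms: none
Why: Copper-catalysed Grignard opening of a terminal epoxide is an SN2 attack at the unsubstituted CH2, so the C–O stereocentre of 1 is untouched and becomes (S)-C4 of 4.

Step 2
Reactants: 4 (4S)-tridec-12-en-4-ol; 5 but-3-en-2-one
Product: 6 (3E,12S)-12-hydroxypentadec-3-en-2-one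
Conditions: 5 (3 equiv), second-generation Grubbs catalyst RuCl2(=CHPh)(PCy3)(H2IMes) (5 mol%), CH2Cl2, 40 °C
Reagents that add atoms: none
Why: Olefin cross-metathesis of a terminal alkene with an electron-poor vinyl ketone, which does not homodimerise, should give the cross product as the E-enone; the ruthenium carbene tolerates the free carbinol.

Step 3
Reactants: 6 (3E,12S)-12-hydroxypentadec-3-en-2-one; 7 dimethyl malonate
Product: 11 5-[(8S)-8-hydroxyundecyl]cyclohexane-1,3-dione, via Michael adduct 8 (not isolated), via dioxo ester 9 (not isolated), via dioxo acid 10 (not isolated)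
Conditions: NaOMe (1.2 equiv), MeOH, reflux; then 2 M aq. NaOH, 80 °C; then HCl to pH 2, 80 °C
Reagents that add atoms: none
Why: Sodium dimethyl malonate adds in Michael fashion to the β-carbon (C4) of enone 6 to give 8; under the equilibrating methoxide conditions the methyl-ketone enolate (C1) then attacks one malonate ester carbonyl in a Claisen (Dieckmann-type) acylation, closing the six-membered ring in 6-(enolendo)-exo-trig mode to give 9 as its doubly stabilised sodium enolate, whose formation pulls both reversible steps forward. Hydroxide then saponifies the remaining ester, and acidification with warming decarboxylates β-keto acid 10 to dione 11. The closest known reaction type is the malonate–enone annulation used for dimedone and other 5-substituted cyclohexane-1,3-diones. No stereocentre is created in 11, because C5 carries two identical ring arms and the epimers of 8–10 converge, and the remote (S)-carbinol is never ionised or oxidised. The step needs only chemoselectivity: 1,4- over 1,2-addition is secured by the soft, reversibly adding malonate, and closure through the methyl rather than the internal methylene enolate because only the former gives a strain-free six-membered ring (the latter would give a cyclobutanone). The free hydroxyl may transesterify reversibly, but every ester is hydrolysed before decarboxylation.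

Step 4
Reactants: 11 5-[(8S)-8-hydroxyundecyl]cyclohexane-1,3-dione
Product: 12 3-(benzyloxy)-5-[(8S)-8-hydroxyundecyl]cyclohex-2-en-1-one (C5 epimers)
Conditions: BnOH (5 equiv), TsOH·H2O (5 mol%), toluene, reflux, Dean–Stark trap; NaHCO3 work-up
Reagents that add atoms: benzyl alcohol, OCc1ccccc1
Why: Acid-catalysed enol etherification of a cyclic 1,3-dione with azeotropic water removal gives the vinylogous ester; excess primary benzyl alcohol should outcompete the hindered secondary carbinol, and the new C5 stereocentre is erased on aromatisation.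

Step 5
Reactants: 6 (3E,12S)-12-hydroxypentadec-3-en-2-one; 13 diethyl malonate
Product: 15 ethyl 6-[(8S)-8-hydroxyundecyl]-2,4-dioxocyclohexane-1-carboxylate, via diethyl Michael adduct 14 (not isolated)
Conditions: NaOEt (1.2 equiv), EtOH, reflux; then 1 M HCl to pH 3, 0 °C
Reagents that add atoms: none
Why: The same Michael–Dieckmann annulation as step 3, run with diethyl malonate in ethanol and stopped by cold acidification before any saponification, so that the carbon destined to be the western carboxyl is kept as an ethyl ester, which is less open than a methyl ester to bromide-induced O-dealkylation and decarboxylation in the warm DMF of step 6; the ring stereocentres are removed in step 6.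

Step 6
Reactants: 15 ethyl 6-[(8S)-8-hydroxyundecyl]-2,4-dioxocyclohexane-1-carboxylate
Product: 16 ethyl 2,4-dihydroxy-6-[(8S)-8-hydroxyundecyl]benzoate
Conditions: Br2 (1.05 equiv), DMF, 0 °C → 70 °C
Reagents that add atoms: none
Why: Bromination of the enolised dione followed by dehydrobromination is the established aromatisation of 6-alkyl-2,4-dioxocyclohexanecarboxylates to 6-alkyl-2,4-dihydroxybenzoates; the ethyl ester and a temperature held below 80 °C should prevent ester loss, and the single equivalent of Br2 is consumed by the enol at 0 °C before it can oxidise the secondary alcohol.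

Step 7
Reactants: 16 ethyl 2,4-dihydroxy-6-[(8S)-8-hydroxyundecyl]benzoate
Product: 17 ethyl 2,4-bis(benzyloxy)-6-[(8S)-8-hydroxyundecyl]benzoate
Conditions: BnBr (2.5 equiv), K2CO3 (3 equiv), DMF, 60 °C
Reagents that add atoms: benzyl bromide, BrCc1ccccc1
Why: Williamson etherification; K2CO3 ionises only the two phenols, not the aliphatic alcohol, and warm DMF is needed for the hydrogen-bonded ortho phenol.

Step 8
Reactants: 17 ethyl 2,4-bis(benzyloxy)-6-[(8S)-8-hydroxyundecyl]benzoate
Product: 18 2,4-bis(benzyloxy)-6-[(8S)-8-hydroxyundecyl]benzoic acid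
Conditions: KOH (10 equiv), DMSO–H2O (5:1), 110 °C; then 1 M HCl, 0 °C
Reagents that add atoms: potassium hydroxide (KOH), [K+].[OH-]
Why: Saponification of a 2,6-disubstituted ethyl benzoate by acyl–oxygen cleavage needs poorly solvated hydroxide in hot aqueous DMSO; aryl benzyl ethers and the carbinol are stable to base.

Step 9
Reactants: 18 2,4-bis(benzyloxy)-6-[(8S)-8-hydroxyundecyl]benzoic acid
Product: 20 6-[(8S)-8-acetoxyundecyl]-2,4-bis(benzyloxy)benzoic acid, via mixed acetic anhydride 19 (not isolated)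
Conditions: Ac2O (4 equiv), pyridine, DMAP (10 mol%), CH2Cl2, rt; then H2O–THF, NaHCO3, rt; 1 M HCl to pH 3
Reagents that add atoms: acetic anhydride, CC(=O)OC(C)=O
Why: DMAP-catalysed O-acetylation of the secondary alcohol proceeds with retention; the carboxyl group is acetylated transiently to mixed anhydride 19, which water cleaves at the unhindered acetyl carbonyl on work-up.

Step 10
Reactants: 20 6-[(8S)-8-acetoxyundecyl]-2,4-bis(benzyloxy)benzoic acid; 12 3-(benzyloxy)-5-[(8S)-8-hydroxyundecyl]cyclohex-2-en-1-one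
Product: 22 (4S)-11-[3-(benzyloxy)-5-oxocyclohex-3-en-1-yl]undecan-4-yl 6-[(8S)-8-acetoxyundecyl]-2,4-bis(benzyloxy)benzoate, via aroyl chloride 21 (not isolated)
Conditions: 20, (COCl)2 (1.5 equiv), DMF (cat.), CH2Cl2, 0 °C → rt, evaporate; then 12, Et3N (3 equiv), DMAP (1 equiv), toluene, rt → 60 °C
Reagents that add atoms: none
Why: Acid chloride formation followed by DMAP-mediated acyl transfer through the acylpyridinium ion; acylation occurs at oxygen, so the (S)-carbinol configuration is retained, and the vinylogous ester offers no competing nucleophile.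

Step 11
Reactants: 22 (4S)-11-[3-(benzyloxy)-5-oxocyclohex-3-en-1-yl]undecan-4-yl 6-[(8S)-8-acetoxyundecyl]-2,4-bis(benzyloxy)benzoate
Product: 25 (4S)-11-[3-(benzyloxy)-5-hydroxyphenyl]undecan-4-yl 6-[(8S)-8-acetoxyundecyl]-2,4-bis(benzyloxy)benzoate, via silyl dienol ether 23 (not isolated), via cyclohexadienone 24 (not isolated)
Conditions: TMSOTf (1.3 equiv), Et3N (2 equiv), CH2Cl2, 0 °C; then Pd(OAc)2 (1.1 equiv), MeCN, rt
Reagents that add atoms: none
Why: Soft enolisation silylates the ring ketone faster than the acetate, and Saegusa–Ito oxidation with Pd(OAc)2 introduces the second ring double bond; dienone 24 tautomerises irreversibly to the phenol, so the benzyl ether ends on one oxygen and the free OH on the other, and enolisation toward C6 or C4 leads to the same phenol.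

Step 12
Reactants: 25 (4S)-11-[3-(benzyloxy)-5-hydroxyphenyl]undecan-4-yl 6-[(8S)-8-acetoxyundecyl]-2,4-bis(benzyloxy)benzoate
Product: 26 sodium 3-(benzyloxy)-5-[(8S)-8-({6-[(8S)-8-acetoxyundecyl]-2,4-bis(benzyloxy)benzoyl}oxy)undecyl]phenyl sulfate
Conditions: SO3·pyridine (5 equiv), pyridine, 40 °C; then aq. NaHCO3
Reagents that add atoms: sulfur trioxide–pyridine complex, O=S(=O)=O.c1ccncc1; NaHCO3, [Na+].OC([O-])=O
Why: O-Sulfation of a phenol with the SO3–pyridine complex; 25 has a single hydroxyl group, so no selectivity is required, and bicarbonate exchange should give the stable sodium salt.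

Step 13
Reactants: 26 sodium 3-(benzyloxy)-5-[(8S)-8-({6-[(8S)-8-acetoxyundecyl]-2,4-bis(benzyloxy)benzoyl}oxy)undecyl]phenyl sulfate
Product: 27 Integracin D, (4S)-11-[3-hydroxy-5-(sulfooxy)phenyl]undecan-4-yl 6-[(8S)-8-acetoxyundecyl]-2,4-dihydroxybenzoate
Conditions: H2 (1 atm), 10% Pd/C, MeOH–EtOAc, rt; then 0.1 M HCl (1 equiv), 0 °C, extraction (EtOAc–n-BuOH), lyophilise
Reagents that add atoms: none
Why: Catalytic hydrogenolysis cleaves the three aryl benzyl ethers, while the aryl sulfate monoester, the aryl and alkyl esters and both stereocentres are inert to H2 on palladium; brief cold protonation then gives the hydrogen sulfate form.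

**Compound list**

1 | (S)-2-propyloxirane | CCC[C@H]1CO1 | starting material
2 | 8-bromooct-1-ene | C=CCCCCCCBr | starting material
3 | oct-7-enylmagnesium bromide | C=CCCCCCC[Mg]Br | intermediate (not isolated)
4 | (4S)-tridec-12-en-4-ol | CCC[C@@H](CCCCCCCC=C)O | intermediate
5 | but-3-en-2-one | CC(=O)C=C | starting material
6 | (3E,12S)-12-hydroxypentadec-3-en-2-one | CCC[C@@H](CCCCCCC/C=C/C(C)=O)O | intermediate
7 | dimethyl malonate | COC(=O)CC(=O)OC | starting material
8 | dimethyl 2-[(12S)-12-hydroxy-2-oxopentadecan-4-yl]propanedioate (C4 epimers) | CCC[C@@H](CCCCCCCC(CC(C)=O)C(C(=O)OC)C(=O)OC)O | intermediate (not isolated)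
9 | methyl 6-[(8S)-8-hydroxyundecyl]-2,4-dioxocyclohexane-1-carboxylate | CCC[C@@H](CCCCCCCC1CC(=O)CC(=O)C1C(=O)OC)O | intermediate (not isolated)
10 | 6-[(8S)-8-hydroxyundecyl]-2,4-dioxocyclohexane-1-carboxylic acid | CCC[C@@H](CCCCCCCC1CC(=O)CC(=O)C1C(=O)O)O | intermediate (not isolated)
11 | 5-[(8S)-8-hydroxyundecyl]cyclohexane-1,3-dione | CCC[C@@H](CCCCCCCC1CC(=O)CC(=O)C1)O | intermediate
12 | 3-(benzyloxy)-5-[(8S)-8-hydroxyundecyl]cyclohex-2-en-1-one (C5 epimers) | CCC[C@@H](CCCCCCCC1CC(=O)C=C(OCc2ccccc2)C1)O | intermediate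
13 | diethyl malonate | CCOC(=O)CC(=O)OCC | starting material
14 | diethyl 2-[(12S)-12-hydroxy-2-oxopentadecan-4-yl]propanedioate (C4 epimers) | CCC[C@@H](CCCCCCCC(CC(C)=O)C(C(=O)OCC)C(=O)OCC)O | intermediate (not isolated)
15 | ethyl 6-[(8S)-8-hydroxyundecyl]-2,4-dioxocyclohexane-1-carboxylate | CCC[C@@H](CCCCCCCC1CC(=O)CC(=O)C1C(=O)OCC)O | intermediate
16 | ethyl 2,4-dihydroxy-6-[(8S)-8-hydroxyundecyl]benzoate | CCC[C@@H](CCCCCCCc1cc(O)cc(O)c1C(=O)OCC)O | intermediate
17 | ethyl 2,4-bis(benzyloxy)-6-[(8S)-8-hydroxyundecyl]benzoate | CCC[C@@H](CCCCCCCc1cc(OCc2ccccc2)cc(OCc2ccccc2)c1C(=O)OCC)O | intermediate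
18 | 2,4-bis(benzyloxy)-6-[(8S)-8-hydroxyundecyl]benzoic acid | CCC[C@@H](CCCCCCCc1cc(OCc2ccccc2)cc(OCc2ccccc2)c1C(=O)O)O | intermediate
19 | acetic 6-[(8S)-8-acetoxyundecyl]-2,4-bis(benzyloxy)benzoic anhydride | CCC[C@@H](CCCCCCCc1cc(OCc2ccccc2)cc(OCc2ccccc2)c1C(=O)OC(C)=O)OC(C)=O | intermediate (not isolated)
20 | 6-[(8S)-8-acetoxyundecyl]-2,4-bis(benzyloxy)benzoic acid | CCC[C@@H](CCCCCCCc1cc(OCc2ccccc2)cc(OCc2ccccc2)c1C(=O)O)OC(C)=O | intermediate
21 | 6-[(8S)-8-acetoxyundecyl]-2,4-bis(benzyloxy)benzoyl chloride | CCC[C@@H](CCCCCCCc1cc(OCc2ccccc2)cc(OCc2ccccc2)c1C(Cl)=O)OC(C)=O | intermediate (not isolated)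
22 | (4S)-11-[3-(benzyloxy)-5-oxocyclohex-3-en-1-yl]undecan-4-yl 6-[(8S)-8-acetoxyundecyl]-2,4-bis(benzyloxy)benzoate (ring C1 epimers) | CCC[C@@H](CCCCCCCc1cc(OCc2ccccc2)cc(OCc2ccccc2)c1C(=O)O[C@@H](CCC)CCCCCCCC1CC(=O)C=C(OCc2ccccc2)C1)OC(C)=O | intermediate
23 | (4S)-11-[5-(benzyloxy)-3-(trimethylsilyloxy)cyclohexa-2,4-dien-1-yl]undecan-4-yl 6-[(8S)-8-acetoxyundecyl]-2,4-bis(benzyloxy)benzoate | CCC[C@@H](CCCCCCCc1cc(OCc2ccccc2)cc(OCc2ccccc2)c1C(=O)O[C@@H](CCC)CCCCCCCC1CC(OCc2ccccc2)=CC(O[Si](C)(C)C)=C1)OC(C)=O | intermediate (not isolated)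
24 | (4S)-11-[5-(benzyloxy)-3-oxocyclohexa-1,4-dien-1-yl]undecan-4-yl 6-[(8S)-8-acetoxyundecyl]-2,4-bis(benzyloxy)benzoate | CCC[C@@H](CCCCCCCc1cc(OCc2ccccc2)cc(OCc2ccccc2)c1C(=O)O[C@@H](CCC)CCCCCCCC1=CC(=O)C=C(OCc2ccccc2)C1)OC(C)=O | intermediate (not isolated)
25 | (4S)-11-[3-(benzyloxy)-5-hydroxyphenyl]undecan-4-yl 6-[(8S)-8-acetoxyundecyl]-2,4-bis(benzyloxy)benzoate | CCC[C@@H](CCCCCCCc1cc(OCc2ccccc2)cc(OCc2ccccc2)c1C(=O)O[C@@H](CCC)CCCCCCCc1cc(O)cc(OCc2ccccc2)c1)OC(C)=O | intermediate
26 | sodium 3-(benzyloxy)-5-[(8S)-8-({6-[(8S)-8-acetoxyundecyl]-2,4-bis(benzyloxy)benzoyl}oxy)undecyl]phenyl sulfate | CCC[C@@H](CCCCCCCc1cc(OCc2ccccc2)cc(OCc2ccccc2)c1C(=O)O[C@@H](CCC)CCCCCCCc1cc(OCc2ccccc2)cc(OS(=O)(=O)[O-])c1)OC(C)=O.[Na+] | intermediate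
27 | Integracin D | CCC[C@@H](CCCCCCCc1cc(O)cc(O)c1C(=O)O[C@@H](CCC)CCCCCCCc1cc(O)cc(OS(=O)(=O)O)c1)OC(C)=O | target

**Step count**

Total: 13 steps. Longest linear sequence: 11 steps (1, 2, 5, 6, 7, 8, 9, 10, 11, 12, 13); the eastern branch (1, 2, 3, 4) joins at step 10.

**Steps most likely to fail**

Step 10. Acyl transfer from the 2,6-disubstituted aroyl chloride to a secondary carbinol may be too slow because the carbonyl is shielded. The acid chloride could then decay by loss of benzyl chloride from the ortho benzyloxy group, or traces of HCl could hydrolyse the vinylogous ester. The fallback makes the ester bond by SN2 attack of the carboxylate at the carbinol carbon, with two inversions so that the net result is retention. It sets out from 12. Mitsunobu reaction with 4-nitrobenzoic acid (PPh3, diisopropyl azodicarboxylate, THF, 0 °C) should give the inverted (4R)-11-[3-(benzyloxy)-5-oxocyclohex-3-en-1-yl]undecan-4-yl 4-nitrobenzoate F1. Brief cold methanolysis (K2CO3, MeOH, 0 °C), kept short so that the benzyl vinylogous ester is not exchanged, should release 3-(benzyloxy)-5-[(8R)-8-hydroxyundecyl]cyclohex-2-en-1-one F2. A second Mitsunobu reaction of F2 with acid 20 (PPh3, diisopropyl azodicarboxylate, toluene, rt) inverts again and comes back to the route at 22.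

Step 11. Silylation may also enolise the acetate, or the palladium enolate may be protonated back to the enone instead of undergoing β-hydride elimination, so dehydrogenation stalls. The fallback replaces the palladium step by selenoxide syn-elimination and sets out from 23, generated as in step 11. Treatment with PhSeCl (CH2Cl2, −78 °C) should give (4S)-11-[3-(benzyloxy)-5-oxo-6-(phenylselanyl)cyclohex-3-en-1-yl]undecan-4-yl 6-[(8S)-8-acetoxyundecyl]-2,4-bis(benzyloxy)benzoate F3. Oxidation (H2O2, pyridine, CH2Cl2, 0 °C) should give (4S)-11-[3-(benzyloxy)-5-oxo-6-(phenylseleninyl)cyclohex-3-en-1-yl]undecan-4-yl 6-[(8S)-8-acetoxyundecyl]-2,4-bis(benzyloxy)benzoate F4, which is not isolated. Spontaneous elimination gives dienone 24, which tautomerises, so the fallback comes back to the route at 25.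

Step 13. The sulfate monoester salt may lose SO3 by solvolysis during chromatography, on the catalyst surface or during protonation, and the amphiphilic salt may debenzylate slowly or incompletely. The fallback carries the sulfate as a neutral, chromatographable diester and unmasks it together with the benzyl ethers; it sets out from 25. 2,2,2-Trichloroethyl chlorosulfate (Et3N, DMAP, THF, 0 °C → rt) should give (4S)-11-{3-(benzyloxy)-5-[(2,2,2-trichloroethoxy)sulfonyloxy]phenyl}undecan-4-yl 6-[(8S)-8-acetoxyundecyl]-2,4-bis(benzyloxy)benzoate F5. Transfer hydrogenolysis (10% Pd/C, ammonium formate, MeOH, rt) should cleave the trichloroethyl group and the three benzyl ethers in one operation to give ammonium 3-hydroxy-5-[(8S)-8-({6-[(8S)-8-acetoxyundecyl]-2,4-dihydroxybenzoyl}oxy)undecyl]phenyl sulfate F6. Cold protonation (0.1 M HCl, 0 °C) comes back to the route at 27.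

**Further compounds**

F1 | step 10 | (4R)-11-[3-(benzyloxy)-5-oxocyclohex-3-en-1-yl]undecan-4-yl 4-nitrobenzoate | CCC[C@H](CCCCCCCC1CC(=O)C=C(OCc2ccccc2)C1)OC(=O)c1ccc(cc1)[N+](=O)[O-]
F2 | step 10 | 3-(benzyloxy)-5-[(8R)-8-hydroxyundecyl]cyclohex-2-en-1-one | CCC[C@H](CCCCCCCC1CC(=O)C=C(OCc2ccccc2)C1)O
F3 | step 11 | (4S)-11-[3-(benzyloxy)-5-oxo-6-(phenylselanyl)cyclohex-3-en-1-yl]undecan-4-yl 6-[(8S)-8-acetoxyundecyl]-2,4-bis(benzyloxy)benzoate | CCC[C@@H](CCCCCCCc1cc(OCc2ccccc2)cc(OCc2ccccc2)c1C(=O)O[C@@H](CCC)CCCCCCCC1CC(OCc2ccccc2)=CC(=O)C1[Se]c1ccccc1)OC(C)=O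
F4 | step 11 | (4S)-11-[3-(benzyloxy)-5-oxo-6-(phenylseleninyl)cyclohex-3-en-1-yl]undecan-4-yl 6-[(8S)-8-acetoxyundecyl]-2,4-bis(benzyloxy)benzoate | CCC[C@@H](CCCCCCCc1cc(OCc2ccccc2)cc(OCc2ccccc2)c1C(=O)O[C@@H](CCC)CCCCCCCC1CC(OCc2ccccc2)=CC(=O)C1[Se](=O)c1ccccc1)OC(C)=O
F5 | step 13 | (4S)-11-{3-(benzyloxy)-5-[(2,2,2-trichloroethoxy)sulfonyloxy]phenyl}undecan-4-yl 6-[(8S)-8-acetoxyundecyl]-2,4-bis(benzyloxy)benzoate | CCC[C@@H](CCCCCCCc1cc(OCc2ccccc2)cc(OCc2ccccc2)c1C(=O)O[C@@H](CCC)CCCCCCCc1cc(OCc2ccccc2)cc(OS(=O)(=O)OCC(Cl)(Cl)Cl)c1)OC(C)=O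
F6 | step 13 | ammonium 3-hydroxy-5-[(8S)-8-({6-[(8S)-8-acetoxyundecyl]-2,4-dihydroxybenzoyl}oxy)undecyl]phenyl sulfate | CCC[C@@H](CCCCCCCc1cc(O)cc(O)c1C(=O)O[C@@H](CCC)CCCCCCCc1cc(O)cc(OS(=O)(=O)[O-])c1)OC(C)=O.[NH4+]
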